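**Retrosynthet­ic overview**
1. Target 16 ⇐ 4,7-dibromoindole 14 (late electrophilic bromination at C3, then C2) ⇐ N-sulfonylindole 13 (desulfonylation).
2. 13 ⇐ 2,3-diethynylpyrrole 10 + CBr4 11: ring A is disconnected at C5–C6 and at both C–Br bonds in one Bergman cycloaromatization with bromine-atom capture.
3. 10 ⇐ 9 ⇐ 3-bromo-2-iodopyrrole 6 + trimethylsilylacetylene 7 (twofold Sonogashira coupling, then desilylation); 6 ⇐ 4 ⇐ 1 + 2.
4. Order of rings: the pyrrole ring B comes with starting material 1; the benzene ring A is the only ring made, in step 5.
5. Structural basis: ring A carries its two bromines para to each other on C4 and C7, the atoms on either side of the C5–C6 bond. These are the only two atoms that can bear a radical once C5–C6 is forged between ethynyl groups standing on C3a and C7a.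

Key step: step 5

Remark on the chemistry: pyrroles are numbered as pyrroles and indoles as indoles, so pyrrole C2 and C3 become indole C7a and C3a. Phenylsulfonyl is chosen for nitrogen in place of tosyl or a silyl group so that the protecting group offers no weak C–H bond to the aryl radicals of step 5.

**Step 1**
Reactants: 1 3-bromo-1-(triisopropylsilyl)pyrrole; 2 benzenesulfonyl chloride
Product: 4 3-bromo-1-(phenylsulfonyl)pyrrole, via 3-bromo-1H-pyrrole 3 (not isolated)
Conditions: Bu4NF (1.0 equiv), THF, 0 °C, aqueous wash, dry (Na2SO4); then NaH, PhSO2Cl, THF, 0 °C to rt
Reagents that add atoms: none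
Why: Fluoride cleaves the N–Si bond and the sensitive 3-bromopyrrole 3, kept cold in solution, is N-sulfonylated at once as its sodium salt (desilylation followed by N-sulfonylation of a pyrrolide).

**Step 2**
Reactants: 4 3-bromo-1-(phenylsulfonyl)pyrrole
Product: 6 3-bromo-2-iodo-1-(phenylsulfonyl)pyrrole, via 3-bromo-2-lithio-1-(phenylsulfonyl)pyrrole 5 (not isolated)
Conditions: LiN(i-Pr)2 (1.1 equiv), THF, −78 °C; then I2, −78 °C
Reagents that add atoms: iodine, II
Why: Directed lithiation removes the most acidic proton, at C2 between the sulfonylated nitrogen and the C3 bromine, and at −78 °C the amide base should cause neither bromine–lithium exchange nor halogen migration before the fast electrophile iodine traps the kinetic C2 anion.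

**Step 3**
Reactants: 6 3-bromo-2-iodo-1-(phenylsulfonyl)pyrrole; 7 trimethylsilylacetylene (3 equiv)
Product: 9 1-(phenylsulfonyl)-2,3-bis[(trimethylsilyl)ethynyl]pyrrole, via 3-bromo-1-(phenylsulfonyl)-2-[(trimethylsilyl)ethynyl]pyrrole 8 (not isolated)
Conditions: PdCl2(PhCN)2 (cat.), [HP(t-Bu)3]BF4 (cat.), CuI (cat.), i-Pr2NH, degassed 1,4-dioxane, rt then 50 °C
Reagents that add atoms: none
Why: Twofold Sonogashira coupling, in which the C2–I bond should react first at room temperature and the electron-rich bulky phosphine then carries oxidative addition into the slower C3–Br bond; the hindered secondary amine should leave the N-sulfonyl group alone.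

**Step 4**
Reactants: 9 1-(phenylsulfonyl)-2,3-bis[(trimethylsilyl)ethynyl]pyrrole
Product: 10 2,3-diethynyl-1-(phenylsulfonyl)pyrrole
Conditions: K2CO3 (cat.), MeOH/THF, 0 °C, short reaction time; neutral buffer quench
Reagents that add atoms: none
Why: Methoxide-induced protodesilylation of alkynylsilanes is much faster at 0 °C than methanolysis of the N-sulfonyl group, so both terminal alkynes should be freed with nitrogen still protected; 10 is kept cold in solution and used at once.

**Step 5**
Reactants: 10 2,3-diethynyl-1-(phenylsulfonyl)pyrrole; 11 carbon tetrabromide
Product: 13 4,7-dibromo-1-(phenylsulfonyl)indole, via 1-(phenylsulfonyl)-4,7-didehydroindole diradical 12 (not isolated)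
Conditions: CBr4 (50 equiv), degassed PhCl (10 at 5 mM), sealed tube, 180 °C, dark
Reagents that add atoms: none
Why: Proposed new method: the pyrrole C2=C3 bond locks the two ethynyl groups cis, so heating should trigger a Bergman cycloaromatization in which the terminal alkyne carbons bond to each other (the new C5–C6 bond) and the internal ones become the sigma-radical centres C4 and C7 of diradical 12, each of which then takes a bromine atom from the weak C–Br bond of CBr4. The nearest established reaction is the thermal Bergman cyclization of benzo-fused enediynes in which the 1,4-didehydroarene is intercepted by a halogen-atom donor such as CCl4; neither a pyrrole as the fused ring nor CBr4 as the donor has precedent. Ring A, the six-membered benzo ring, closes through this one C5–C6 bond in a unimolecular C1–C6 cycloaromatization of the hex-3-ene-1,5-diyne unit (formally endo with respect to both alkynes), and no stereocentre arises. The 4,7-dibromo pattern requires no regiocontrol, since radical character can only develop at the two internal alkyne carbons. The selectivity that matters is kinetic: bromine abstraction must beat retro-cyclization of 12, hydrogen abstraction, attack of the C7 radical on the sulfonyl phenyl ring and chain addition of CBr3 radicals to unreacted alkyne, which the large excess of CBr4, the absence of weak C–H bonds in solvent and N-substituent, and the 5 mM dilution of 10 (cyclization is first order in 10, oligomerization second order) are chosen to secure. Since a five-membered ring splays its two substituents more than a benzene ring does and so lengthens the distance between the alkyne termini, a higher barrier and therefore 180 °C in a sealed tube are assumed, and the N-sulfonyl group should both buttress the C2 alkyne toward its neighbour and keep the pyrrole ring inert to electrophilic bromine.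

**Step 6**
Reactants: 13 4,7-dibromo-1-(phenylsulfonyl)indole
Product: 14 4,7-dibromoindole
Conditions: Cs2CO3, THF/MeOH (2:1), rt
Reagents that add atoms: none
Why: Methoxide attacks sulfur and expels the indolide, a good leaving group here because of the two bromines, while the aryl bromides are inert to these conditions (base-mediated N-desulfonylation by methanolysis).

**Step 7**
Reactants: 14 4,7-dibromoindole
Product: 16 2,3,4,7-tetrabromoindole, via 3,4,7-tribromoindole 15 (not isolated)
Conditions: NBS (2.1 equiv), anhydrous THF, −78 °C to rt, dark
Reagents that add atoms: N-bromosuccinimide, O=C1CCC(=O)N1Br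
Why: Electrophilic bromination should first take the most nucleophilic carbon C3 to give 15 and then C2 (attack at C3 followed by 1,2-bromine shift of the 3,3-dibromoindolenine, or direct C2 attack); the already brominated ring A is deactivated and water is excluded to prevent oxindole formation.

**Compound list**
1 | 3-bromo-1-(triisopropylsilyl)pyrrole | CC(C)[Si](C(C)C)(C(C)C)n1ccc(Br)c1 | starting material
2 | benzenesulfonyl chloride | O=S(=O)(Cl)c1ccccc1 | starting material
3 | 3-bromo-1H-pyrrole | Brc1cc[nH]c1 | intermediate
4 | 3-bromo-1-(phenylsulfonyl)pyrrole | Brc1ccn(S(=O)(=O)c2ccccc2)c1 | intermediate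
5 | 3-bromo-2-lithio-1-(phenylsulfonyl)pyrrole | [Li]c1c(Br)ccn1S(=O)(=O)c1ccccc1 | intermediate
6 | 3-bromo-2-iodo-1-(phenylsulfonyl)pyrrole | Ic1c(Br)ccn1S(=O)(=O)c1ccccc1 | intermediate
7 | trimethylsilylacetylene | C[Si](C)(C)C#C | starting material
8 | 3-bromo-1-(phenylsulfonyl)-2-[(trimethylsilyl)ethynyl]pyrrole | C[Si](C)(C)C#Cc1c(Br)ccn1S(=O)(=O)c1ccccc1 | intermediate
9 | 1-(phenylsulfonyl)-2,3-bis[(trimethylsilyl)ethynyl]pyrrole | C[Si](C)(C)C#Cc1ccn(S(=O)(=O)c2ccccc2)c1C#C[Si](C)(C)C | intermediate
10 | 2,3-diethynyl-1-(phenylsulfonyl)pyrrole | C#Cc1ccn(S(=O)(=O)c2ccccc2)c1C#C | intermediate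
11 | carbon tetrabromide | BrC(Br)(Br)Br | starting material
12 | 1-(phenylsulfonyl)-4,7-didehydroindole diradical | O=S(=O)(c1ccccc1)n1ccc2[c]cc[c]c21 | intermediate
13 | 4,7-dibromo-1-(phenylsulfonyl)indole | Brc1ccc(Br)c2c1ccn2S(=O)(=O)c1ccccc1 | intermediate
14 | 4,7-dibromoindole | Brc1ccc(Br)c2[nH]ccc12 | intermediate
15 | 3,4,7-tribromoindole | Brc1c[nH]c2c(Br)ccc(Br)c12 | intermediate
16 | 2,3,4,7-tetrabromoindole | Brc1[nH]c2c(Br)ccc(Br)c2c1Br | target

Total step count: 7. Longest linear sequence: 7 steps (1 to 16).

**The three steps most likely to fail**

The first risk is step 5, the one proposed new method of the route. Bromine transfer to the diradical may be too slow relative to oligomerization of 10, chain addition of CBr4 across its terminal alkynes, or reopening of the diradical at the temperature that the pyrrole-fused system demands. The fallback gives up building ring A on the pyrrole and instead takes a benzene ring that already holds both bromines. It sets out from no numbered compound of the route but from commercial 1,4-dibromo-2-nitrobenzene F1, which is treated with CH2=CHMgBr (3 equiv) in THF at −40 °C in a Bartoli indole synthesis. In F1 one ortho position of the nitro group is blocked by bromine, so the [3,3]-sigmatropic shift can only reach the free ortho carbon, and cyclization with loss of water should give 4,7-dibromoindole 14. The fallback comes back to the route at 14, from which step 7 is run unchanged.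

The second risk is step 7. The second bromination may stall at the deactivated tribromoindole 15, or the 3,3-dibromoindolenine may be diverted to oxindole-type products by traces of water. The fallback sets out from 13 and replaces steps 6 and 7, so that C2 is brominated through deprotonation instead of electrophilic substitution. Lithiation of 13 at C2 with LiN(i-Pr)2 in THF at −78 °C, directed by the sulfonyl group, and quenching with BrCCl2CCl2Br should give 2,4,7-tribromo-1-(phenylsulfonyl)indole F2. Treatment of F2 with Cs2CO3 in THF/MeOH should then free 2,4,7-tribromoindole F3. One equivalent of NBS in DMF at 0 °C should brominate F3 at C3, its only open nucleophilic position, and the route is rejoined at the target 16.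

The third risk is step 3. Oxidative addition into the C3–Br bond may stall after the first coupling, while copper-mediated homocoupling uses up the alkyne. The fallback sets out from 8, isolated after coupling at the iodide alone at room temperature, and from 7. Compound 7 is deprotonated with n-BuLi in THF at −78 °C and transmetalated with ZnCl2 to chloro[(trimethylsilyl)ethynyl]zinc F4. Copper-free and amine-free Negishi coupling of F4 with 8, catalysed by Pd(PPh3)4 in THF at 60 °C, should give 9, where the route is rejoined.

**Further compounds**
F1 | step 5 | 1,4-dibromo-2-nitrobenzene | O=[N+]([O-])c1cc(Br)ccc1Br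
F2 | step 7 | 2,4,7-tribromo-1-(phenylsulfonyl)indole | Brc1cc2c(Br)ccc(Br)c2n1S(=O)(=O)c1ccccc1
F3 | step 7 | 2,4,7-tribromoindole | Brc1cc2c(Br)ccc(Br)c2[nH]1
F4 | step 3 | chloro[(trimethylsilyl)ethynyl]zinc | C[Si](C)(C)C#C[Zn]Cl
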